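The depside is disconnected at its ester carbonyl, a lone carbon that links ring A C1 (flanked by the C2 oxygen and the C6 heptyl chain) to the oxygen on ring B C4 and can therefore come from carbon monoxide. One palladium-catalysed aryloxycarbonylation unites a ring-A aryl iodide, CO and a ring-B phenol, forming the C1–C(=O) and C(=O)–O bonds together; the phenoxide is delivered at palladium, not at a shielded carbonyl. The iodide is the dibenzyl ether of 5-heptylresorcinol iodinated beside the chain (symmetry makes this unambiguous); the phenol is tert-butyl 2-heptyl-4-hydroxy-6-methoxybenzoate. Debenzylation, methylation of the ring A C4 hydroxyl that is not hydrogen-bonded to the carbonyl, and ester acidolysis finish the synthesis.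

Key step: step 6

Remark: the target has no stereocentre, axis or stereogenic double bond, so it is a single achiral compound and no step needs stereocontrol.
Ring labels: ring A is the acyl ring (C1 depside carbonyl, C2 OH, C4 OMe, C6 heptyl); ring B is the benzoic acid ring (C1 CO2H, C2 heptyl, C4 depside oxygen, C6 OMe).

Step 1
Reactants: 1 3,5-bis(benzyloxy)benzyl bromide; 2 hexylmagnesium bromide
Product: 3 1,3-bis(benzyloxy)-5-heptylbenzene
Conditions: Li2CuCl4 (3 mol %), THF, slow addition of 2, −78 → 0 °C
Reagents that add atoms: none
Why: Kochi-type copper-catalysed sp3–sp3 cross-coupling of a benzylic bromide with a primary alkyl Grignard reagent should join CH2 and hexyl into the heptyl chain, the benzyl ethers being inert and slow addition at low temperature limiting Wurtz homocoupling.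

Step 2
Reactants: 3 1,3-bis(benzyloxy)-5-heptylbenzene
Product: 4 1,5-bis(benzyloxy)-3-heptyl-2-iodobenzene
Conditions: NIS (1.05 equiv), TFA (cat.), MeCN, 0 °C → rt, dark
Reagents that add atoms: N-iodosuccinimide, O=C1CCC(=O)N1I
Why: Electrophilic aromatic iodination of the symmetric resorcinol diether should occur at one of the two equivalent positions beside the heptyl chain (ortho to one ether, para to the other), the position between the two benzyloxy groups being more crowded, so a single mono-iodide is expected.

Step 3
Reactants: 5 2-methoxy-6-methylbenzoic acid; 6 1-iodohexane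
Product: 7 2-heptyl-6-methoxybenzoic acid
Conditions: LDA (2.2 equiv), THF, −78 → 0 °C; then 6, −78 °C → rt; aq. HCl
Reagents that add atoms: none
Why: Lateral (benzylic) lithiation of the o-toluic acid as its carboxylate dianion, followed by SN2 alkylation with the primary iodide at the benzylic carbon, should extend the methyl group to heptyl.

Step 4
Reactants: 7 2-heptyl-6-methoxybenzoic acid
Product: 8 tert-butyl 2-heptyl-6-methoxybenzoate
Conditions: tert-butyl 2,2,2-trichloroacetimidate (2.5 equiv), BF3·OEt2 (10 mol %), cyclohexane/CH2Cl2, rt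
Reagents that add atoms: tert-butyl 2,2,2-trichloroacetimidate, CC(C)(C)OC(=N)C(Cl)(Cl)Cl
Why: Acid-catalysed O-tert-butylation with the trichloroacetimidate makes the ester by attack of the carboxyl oxygen on a tert-butyl cation equivalent, so the crowding of the 2,6-disubstituted carbonyl carbon does not matter.

Step 5
Reactants: 8 tert-butyl 2-heptyl-6-methoxybenzoate
Product: 10 tert-butyl 2-heptyl-4-hydroxy-6-methoxybenzoate, via C4 pinacol boronate 9 (not isolated)
Conditions: [Ir(OMe)(cod)]2 (1.5 mol %), dtbpy (3 mol %), B2pin2 (1.0 equiv), THF, 80 °C; evaporate; Oxone (1.1 equiv), acetone/H2O, rt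
Reagents that add atoms: potassium peroxymonosulfate (Oxone), [K+].[O-]S(=O)(=O)OO; bis(pinacolato)diboron, CC1(C)OB(OC1(C)C)B1OC(C)(C)C(C)(C)O1 (its boron is kept only in intermediate 9)
Why: Iridium-catalysed C–H borylation is sterically governed and should functionalise C4, the only ring C–H without an ortho substituent, after which the crude boronate undergoes ipso-hydroxylation with Oxone in the same flask without affecting the tert-butyl ester or the methyl ether.

Step 6
Reactants: 4 1,5-bis(benzyloxy)-3-heptyl-2-iodobenzene; 10 tert-butyl 2-heptyl-4-hydroxy-6-methoxybenzoate; 11 carbon monoxide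
Product: 12 tert-butyl 4-{[2,4-bis(benzyloxy)-6-heptylbenzoyl]oxy}-2-heptyl-6-methoxybenzoate
Conditions: Pd(OAc)2 (5 mol %), Xantphos (7.5 mol %), Et3N (3 equiv), CO (10 bar), toluene, 4 Å MS, 100 °C
Reagents that add atoms: none
Why: Pd(0) adds oxidatively to the C–I bond of 4, CO inserts to give an aroylpalladium(II) iodide, the phenoxide formed from 10 and triethylamine replaces iodide at palladium, and C(acyl)–O reductive elimination releases the aryl ester and Pd(0). The closest known reaction type is the palladium-catalysed aryloxycarbonylation of aryl iodides with phenols under CO with a wide-bite-angle diphosphine, which tolerates ortho substituents. No ring is closed and no stereocentre is formed. The selectivity needed is carbonylative coupling over direct C–O coupling, hydrodeiodination and intramolecular C–H arylation of the neighbouring benzyl ether; the two ortho groups of 4 retard direct reductive elimination, while CO pressure, Xantphos and an amine base (no carboxylate or carbonate to assist C–H metalation) should keep the acyl pathway dominant. The para ester of 10 makes its hydroxyl acidic enough for triethylamine, and it is the only nucleophile present, the tert-butyl ester and benzyl ethers being inert. Because the ester oxygen is transferred at the metal, the shielding of ring A C1 by the C2 benzyloxy and C6 heptyl groups, which hampers a classical acylation, is bypassed.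

Step 7
Reactants: 12 tert-butyl 4-{[2,4-bis(benzyloxy)-6-heptylbenzoyl]oxy}-2-heptyl-6-methoxybenzoate
Product: 13 tert-butyl 2-heptyl-4-[(6-heptyl-2,4-dihydroxybenzoyl)oxy]-6-methoxybenzoate
Conditions: H2 (1 atm), 10% Pd/C, EtOAc, rt
Reagents that add atoms: none
Why: Catalytic hydrogenolysis should cleave both benzyl ethers while the diaryl ester and the tert-butyl ester are untouched, and a neutral non-nucleophilic solvent excludes transesterification.

Step 8
Reactants: 13 tert-butyl 2-heptyl-4-[(6-heptyl-2,4-dihydroxybenzoyl)oxy]-6-methoxybenzoate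
Product: 14 tert-butyl 2-heptyl-4-[(6-heptyl-2-hydroxy-4-methoxybenzoyl)oxy]-6-methoxybenzoate
Conditions: MeI (1.1 equiv), K2CO3 (1.1 equiv), acetone, rt
Reagents that add atoms: iodomethane, CI
Why: Williamson O-alkylation with one equivalent of reagent should take place only at the ring A C4 hydroxyl, because the C2 hydroxyl is held in an intramolecular hydrogen bond to the depside carbonyl and is much less acidic and nucleophilic, as in the selective 4-O-alkylation of 2,4-dihydroxybenzoate esters.

Step 9
Reactants: 14 tert-butyl 2-heptyl-4-[(6-heptyl-2-hydroxy-4-methoxybenzoyl)oxy]-6-methoxybenzoate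
Product: 15 2-heptyl-4-[(6-heptyl-2-hydroxy-4-methoxybenzoyl)oxy]-6-methoxybenzoic acid
Conditions: TFA/CH2Cl2 (1:3), 0 °C → rt
Reagents that add atoms: none
Why: Acidolysis of the tert-butyl ester (alkyl–oxygen cleavage with loss of isobutene) should free the ring B carboxylic acid without touching the diaryl ester, the methyl ethers or the acyl-deactivated phenol ring.

Compound list
1 | 3,5-bis(benzyloxy)benzyl bromide | BrCc1cc(OCc2ccccc2)cc(OCc2ccccc2)c1 | starting material
2 | hexylmagnesium bromide | CCCCCC[Mg]Br | starting material
3 | 1,3-bis(benzyloxy)-5-heptylbenzene | CCCCCCCc1cc(OCc2ccccc2)cc(OCc2ccccc2)c1 | intermediate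
4 | 1,5-bis(benzyloxy)-3-heptyl-2-iodobenzene | CCCCCCCc1cc(OCc2ccccc2)cc(OCc2ccccc2)c1I | intermediate
5 | 2-methoxy-6-methylbenzoic acid | COc1cccc(C)c1C(=O)O | starting material
6 | 1-iodohexane | CCCCCCI | starting material
7 | 2-heptyl-6-methoxybenzoic acid | CCCCCCCc1cccc(OC)c1C(=O)O | intermediate
8 | tert-butyl 2-heptyl-6-methoxybenzoate | CCCCCCCc1cccc(OC)c1C(=O)OC(C)(C)C | intermediate
9 | tert-butyl 2-heptyl-6-methoxy-4-(4,4,5,5-tetramethyl-1,3,2-dioxaborolan-2-yl)benzoate | CCCCCCCc1cc(B2OC(C)(C)C(C)(C)O2)cc(OC)c1C(=O)OC(C)(C)C | intermediate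
10 | tert-butyl 2-heptyl-4-hydroxy-6-methoxybenzoate | CCCCCCCc1cc(O)cc(OC)c1C(=O)OC(C)(C)C | intermediate
11 | carbon monoxide | [C-]#[O+] | starting material
12 | tert-butyl 4-{[2,4-bis(benzyloxy)-6-heptylbenzoyl]oxy}-2-heptyl-6-methoxybenzoate | CCCCCCCc1cc(OCc2ccccc2)cc(OCc2ccccc2)c1C(=O)Oc1cc(CCCCCCC)c(C(=O)OC(C)(C)C)c(OC)c1 | intermediate
13 | tert-butyl 2-heptyl-4-[(6-heptyl-2,4-dihydroxybenzoyl)oxy]-6-methoxybenzoate | CCCCCCCc1cc(O)cc(O)c1C(=O)Oc1cc(CCCCCCC)c(C(=O)OC(C)(C)C)c(OC)c1 | intermediate
14 | tert-butyl 2-heptyl-4-[(6-heptyl-2-hydroxy-4-methoxybenzoyl)oxy]-6-methoxybenzoate | CCCCCCCc1cc(OC)cc(O)c1C(=O)Oc1cc(CCCCCCC)c(C(=O)OC(C)(C)C)c(OC)c1 | intermediate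
15 | 2-heptyl-4-[(6-heptyl-2-hydroxy-4-methoxybenzoyl)oxy]-6-methoxybenzoic acid | CCCCCCCc1cc(OC)cc(O)c1C(=O)Oc1cc(CCCCCCC)c(C(=O)O)c(OC)c1 | target

Total step count: 9. Longest linear sequence: 7 steps (steps 3, 4, 5, 6, 7, 8 and 9, from 2-methoxy-6-methylbenzoic acid); the ring A branch (steps 1 and 2) joins at step 6.

Steps most likely to fail

Step 6. The doubly ortho-substituted, electron-rich iodide may undergo slow oxidative addition or slow acyl transfer. Reduction of the C–I bond, hydrolysis of the aroylpalladium species by adventitious water, or cyclisation onto a benzyl ring could then compete. The fallback abandons the carbonylation for a classical acylation through an acyl chloride. It sets out from iodide 4 and uses phenol 10. Iodine–magnesium exchange (i-PrMgCl·LiCl, THF, 0 °C → rt) and a CO2 quench should give 2,4-bis(benzyloxy)-6-heptylbenzoic acid F1. Oxalyl chloride with catalytic DMF in CH2Cl2 should convert it into 2,4-bis(benzyloxy)-6-heptylbenzoyl chloride F2. Addition of F2 to the preformed sodium phenoxide of 10 (NaH, THF, 0 °C → rt) should give the ester and return to the route at 12.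

Step 5. Site control in the C–H borylation may be incomplete (attack at the C–H next to the methoxy group), the hindered arene may react slowly, or the one-pot oxidation may be unclean. The fallback builds the ring B oxygenation pattern by electrophilic substitution and chelation control instead. It sets out from 3. Vilsmeier–Haack formylation (POCl3, DMF) beside the heptyl chain should give 2,4-bis(benzyloxy)-6-heptylbenzaldehyde F3. Chelation-controlled removal of the benzyl group ortho to the aldehyde (MgBr2·OEt2, toluene/Et2O, reflux) should give 4-(benzyloxy)-2-heptyl-6-hydroxybenzaldehyde F4. Methylation (MeI, K2CO3, DMF) should give 4-(benzyloxy)-2-heptyl-6-methoxybenzaldehyde F5. Pinnick oxidation (NaClO2, NaH2PO4, 2-methyl-2-butene, t-BuOH/H2O) should give 4-(benzyloxy)-2-heptyl-6-methoxybenzoic acid F6. The trichloroacetimidate esterification of step 4 should give tert-butyl 4-(benzyloxy)-2-heptyl-6-methoxybenzoate F7. Hydrogenolysis (H2, Pd/C, EtOAc) then returns to the route at 10.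

Step 8. Discrimination between the two ring A hydroxyls may be imperfect, or carbonate-generated phenoxide may cause scission or acyl transfer of the diaryl ester. The fallback replaces phenoxide alkylation by a base-free dehydrative etherification. It sets out from 13: Mitsunobu coupling with methanol (MeOH, PPh3, DIAD, THF, 0 °C → rt) activates the alcohol rather than the phenol, so no free phenoxide is formed, and the more acidic ring A C4 hydroxyl should still react preferentially. It returns to the route at 14 without any new intermediate.

Further compounds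
F1 | step 6 | 2,4-bis(benzyloxy)-6-heptylbenzoic acid | CCCCCCCc1cc(OCc2ccccc2)cc(OCc2ccccc2)c1C(=O)O
F2 | step 6 | 2,4-bis(benzyloxy)-6-heptylbenzoyl chloride | CCCCCCCc1cc(OCc2ccccc2)cc(OCc2ccccc2)c1C(=O)Cl
F3 | step 5 | 2,4-bis(benzyloxy)-6-heptylbenzaldehyde | CCCCCCCc1cc(OCc2ccccc2)cc(OCc2ccccc2)c1C=O
F4 | step 5 | 4-(benzyloxy)-2-heptyl-6-hydroxybenzaldehyde | CCCCCCCc1cc(OCc2ccccc2)cc(O)c1C=O
F5 | step 5 | 4-(benzyloxy)-2-heptyl-6-methoxybenzaldehyde | CCCCCCCc1cc(OCc2ccccc2)cc(OC)c1C=O
F6 | step 5 | 4-(benzyloxy)-2-heptyl-6-methoxybenzoic acid | CCCCCCCc1cc(OCc2ccccc2)cc(OC)c1C(=O)O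
F7 | step 5 | tert-butyl 4-(benzyloxy)-2-heptyl-6-methoxybenzoate | CCCCCCCc1cc(OCc2ccccc2)cc(OC)c1C(=O)OC(C)(C)C
F0 | step 8 | none | none
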